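## The problem

Compound 13 is a biflavone in which an acacetin unit and an apigenin unit are held together by a single oxygen. C8 of ring A (the benzo ring of the acacetin chromone) is bonded to the 4'''-oxygen of ring F (the 2-aryl ring of the apigenin chromone). Rings A, C and B are the benzo ring, pyranone and 4-methoxyphenyl ring of the acacetin half (unprimed and singly primed locants); rings D, E and F are the same rings of the apigenin half (doubly and triply primed locants). There is no stereocentre, so the task is one of regio- and chemoselectivity. The ether carbon C8 lies between two oxygen-bearing carbons (C7 and C8a) on a 5-hydroxychromenone, so any substitution or metal-mediated etherification there is hindered and needs a C8 oxygen or halogen installed first. Four phenols must end up free (those at C5 and C5'' are chelated to the C4 carbonyls) while the single 4'-methyl ether stays in place. The pyranone rings open in hot alkali and their C2=C3 bonds can be reduced, and the phloroglucinol-type rings A and D are prone to oxidation and to electrophilic attack at C6 and C8. The enabling feature is that C8 is the carbon para to the C5 hydroxyl of ring A and its partner atom is a phenolic oxygen, which is the connectivity an oxidative phenol coupling leaves behind.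

## Retrosynthesis

**13 ⇒ 12.** Three O–CH2Ph bonds are added back, at O7, O5'' and O7''. Benzyl is preferred to acyl or silyl groups because all three fall in one neutral hydrogenolysis that leaves the methyl ether and the diaryl ether untouched. The forward step only has to spare the two pyranone C2=C3 bonds.

**12 ⇒ 9 + 7.** The C8–O4''' bond is cut. The neighbouring cut, O4'''–C4''', would call for an 8-hydroxyflavone and an activated aryl halide, meaning prior oxygenation of C8 and a hindered substitution. Cutting at C8 uses the C8–H of 9 and the O–H of 7 directly and divides the molecule into two monomeric flavones of nearly equal size. The forward reaction, an oxidative coupling with a trivalent iodine oxidant, must do four things: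
- oxidise only ring A of 9, which is why the C5 hydroxyl is left free in 9 and the C5'' oxygen is blocked in 7;
- bond at C8 and not at C6;
- use the oxygen and not a carbon of 7;
- stop before the product is oxidised further.

**9 ⇒ 8.** The O7–benzyl bond is cut. The 7-hydroxyl of acacetin 8 is para to the C4 carbonyl and the most acidic, while the 5-hydroxyl is tied up in the chelate, so a single alkylation is enough.

**7 ⇒ 6 ⇒ 5.** First the methoxymethyl group on O4''' is added back (6). Then the O1''–C2'' bond of ring E is opened with reduction of C2''=C3'' to the 2'-hydroxychalcone 5. Starting from apigenin is not an option because its alkylation goes to O7 and O4' before O5, so the pattern "5,7-dibenzyl, 4'-free" cannot be reached by selective benzylation. Building ring E places the benzyl groups before the chromone exists. The forward steps are an oxidative cyclisation and a mild acetal cleavage.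

**5 ⇒ 2 + 4.** The Cα=Cβ bond of the enone is cut (Claisen–Schmidt condensation). The phenol of the aldehyde must be masked with a group that survives hydroxide. An aryl silyl ether would not, so the methoxymethyl ether 4 is used.

**2 ⇒ 1 and 4 ⇒ 3.** Two O–benzyl bonds of 2 and the O–CH2OMe bond of 4 are cut, leading to 2,4,6-trihydroxyacetophenone 1 and 4-hydroxybenzaldehyde 3. In 1 the hydroxyl that must stay free is the one chelated to the acetyl group, so two equivalents of alkylating agent should suffice.

## Roads not taken

**Alternative 1:** Ring A is opened at C4a–C5 so that the aryloxy group already sits on the future C8 of an open chain. In the forward direction the pyranone keto ester A2 is treated with base. The extended enolate of the pyranone attacks the ester carbonyl through pyranone C3 (Claisen cyclisation), and enolisation gives the 8-aryloxy-5,7-dihydroxyflavone A1.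
- Merits: the C8–O bond exists before ring A does, so there is no C6/C8 question, no O- versus C-attack question and no oxidant near a phenol. In these respects it is better than the chosen plan.
- Weak points: A2 is an α-aryloxy β,δ-dicarbonyl chain on a base-sensitive pyranone. Its most acidic site is the methylene between ketone and ester, not the position that must become nucleophilic, so the closure needs polyanion chemistry and competes with O-acylation and pyranone opening. A1 still lacks the second chromone, which has to be grown from the aryl bromide over several steps with ring A protected.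
- Comparison: the chosen plan sets convergence against this safer regiochemistry. Both flavones are made by routine steps, joined once and deprotected once.

**Alternative 2:** Ring F is cut at C2'''–C3''' and C4'''–C5''', and the ether oxygen is carried as an ynol ether. In the forward direction the aryl ethynyl ether A4 and methyl coumalate A5 undergo a [4+2] cycloaddition, and loss of CO2 gives the 4-aryloxybenzoate A3.
- Merits: the hindered C–O bond is never formed by substitution or oxidation, and the pyrone cycloaddition with loss of CO2 is a known, para-selective reaction type. Step for step this road carries less risk than the chosen key step.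
- Weak points: A4 is a sensitive ynol ether of a hindered, electron-rich phenol and needs strong base to make. A3 contains neither chromone, so ring A must be acylated ortho to the unmasked hydroxyl and cyclised, and the benzoate must be turned into ring E, all on a crowded diaryl ether.
- Comparison: the step count would be roughly double, with several protecting-group changes. The chosen plan sets its short convergent sequence, and a fallback to 12 made only of known steps, against this.

**Alternative 3:** Ring D is cut at C4a''–C5'' and C8''–C8a''. In the forward direction the bromopyranone A7 and the bis(silyloxy)diene A8 combine in a [4+2] cycloaddition. Loss of HBr, methanol and the silyl groups gives A6 with ring D formed and its hydroxyls free.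
- Merits: the apigenin half needs no protecting groups, and ring D is made late, so it is exposed to few reagents.
- Weak points: the C5=C6 bond of a 4-pyranone is an electron-rich, poor dienophile. Lewis acid or heat strong enough to drive the addition endangers the peri benzyl ether and the diene. More seriously, A7 already contains the C8–O–C4''' ether, so the central problem is only moved into the preparation of A7. A6 also needs the same final hydrogenolysis as 12, so nothing is saved at the end.
- Comparison: the chosen plan attacks the ether bond itself. This alternative is better only in sparing the protection of ring D.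

Key step: step 7

Assumption: the chelated hydroxyl ortho or peri to the carbonyl in 1 and in 8 is taken to be the least reactive towards alkylation, so the partial benzylations of steps 1 and 6 should be selective; acacetin 8 is used as purchased.

## Route

Step 1
Reactants: 1 2,4,6-trihydroxyacetophenone
Product: 2 1-[2,4-bis(benzyloxy)-6-hydroxyphenyl]ethan-1-one
Conditions: BnBr (2.1 equiv), K2CO3 (2.2 equiv), DMF, 0 °C → rt
Reagents that add atoms: benzyl bromide, BrCc1ccccc1
Why: Williamson etherification; the para hydroxyl and one ortho hydroxyl are alkylated, while the remaining ortho hydroxyl is held in a hydrogen bond to the acetyl carbonyl and should stay free with two equivalents of halide.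

Step 2
Reactants: 3 4-hydroxybenzaldehyde
Product: 4 4-(methoxymethoxy)benzaldehyde
Conditions: MOMCl (1.3 equiv), K2CO3, acetone, 0 °C → rt
Reagents that add atoms: chloromethyl methyl ether, COCCl
Why: O-alkylation of the phenoxide with an α-chloro ether; the resulting acetal ether is stable to the hydroxide of step 3 and leaves under mild acid.

Step 3
Reactants: 2 1-[2,4-bis(benzyloxy)-6-hydroxyphenyl]ethan-1-one; 4 4-(methoxymethoxy)benzaldehyde
Product: 5 (E)-1-[2,4-bis(benzyloxy)-6-hydroxyphenyl]-3-[4-(methoxymethoxy)phenyl]prop-2-en-1-one
Conditions: KOH (50% aq., excess), EtOH/THF, rt, 24–48 h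
Reagents that add atoms: none
Why: Claisen–Schmidt condensation of a methyl ketone with a non-enolisable aldehyde; dehydration of the aldol should give the conjugated E-alkene as the thermodynamic product.

Step 4
Reactants: 5 (E)-1-[2,4-bis(benzyloxy)-6-hydroxyphenyl]-3-[4-(methoxymethoxy)phenyl]prop-2-en-1-one
Product: 6 5,7-bis(benzyloxy)-2-[4-(methoxymethoxy)phenyl]-4H-chromen-4-one
Conditions: I2 (10 mol %), DMSO, 120 °C
Reagents that add atoms: none
Why: Iodine-catalysed oxidative cyclisation of a 2'-hydroxychalcone to a flavone with DMSO as terminal oxidant; the only free hydroxyl is the one that becomes O1''.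

Step 5
Reactants: 6 5,7-bis(benzyloxy)-2-[4-(methoxymethoxy)phenyl]-4H-chromen-4-one
Product: 7 5,7-bis(benzyloxy)-2-(4-hydroxyphenyl)-4H-chromen-4-one (5,7-di-O-benzylapigenin)
Conditions: conc. HCl (3 equiv), MeOH/THF, 45 °C
Reagents that add atoms: none
Why: Acid-catalysed acetal exchange removes the methoxymethyl group; benzyl aryl ethers need much stronger acid, so only the 4'''-hydroxyl should be freed.

Step 6
Reactants: 8 acacetin (5,7-dihydroxy-2-(4-methoxyphenyl)-4H-chromen-4-one)
Product: 9 7-(benzyloxy)-5-hydroxy-2-(4-methoxyphenyl)-4H-chromen-4-one (7-O-benzylacacetin)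
Conditions: BnBr (1.1 equiv), K2CO3 (1.5 equiv), DMF, rt
Reagents that add atoms: benzyl bromide, BrCc1ccccc1
Why: Williamson etherification at the most acidic hydroxyl (O7, para to the C4 carbonyl); the 5-hydroxyl is chelated to the carbonyl and should not react with one equivalent of halide.

Step 7
Reactants: 9 7-(benzyloxy)-5-hydroxy-2-(4-methoxyphenyl)-4H-chromen-4-one; 7 5,7-bis(benzyloxy)-2-(4-hydroxyphenyl)-4H-chromen-4-one
Product: 12 7-(benzyloxy)-8-{4-[5,7-bis(benzyloxy)-4-oxo-4H-chromen-2-yl]phenoxy}-5-hydroxy-2-(4-methoxyphenyl)-4H-chromen-4-one, via aryloxyiodane 10 (not isolated), via C8 dienone 11 (not isolated)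
Conditions: PhI(OAc)2 (1.1 equiv, slow addition), 7 (2.5 equiv), 4 Å molecular sieves, CH2Cl2/(CF3)2CHOH 4:1, −20 → 0 °C
Reagents that add atoms: none
Why: Proposed new method: the chelated 5-hydroxyl of 9 exchanges for acetate on trivalent iodine to give aryloxyiodane 10, whose O–I bond ionises in the fluoroalcohol medium with loss of iodobenzene and acetate, leaving a phenoxonium equivalent with positive character at C6 and C8; the 4'''-hydroxyl of 7 adds at C8 to give dienone 11, and loss of the C8 proton re-aromatises ring A to the 5-hydroxy-8-aryloxyflavone 12. The closest known reaction types are the oxidative dearomatisation of phenols by trivalent iodine with capture of an oxygen nucleophile at the para carbon, and the Elbs persulfate oxidation, which functionalises C8 of 5-hydroxyflavones. No ring is closed and no stereocentre survives, because the sp3 carbon of 11 becomes planar again on tautomerisation. Chemoselectivity between the partners rests on 9 being the only component with a free hydroxyl para to an unsubstituted ring carbon: in 7 the 5''-oxygen is benzylated and the carbon para to its phenol carries the electron-poor chromone, so ligand exchange there should be reversible and unproductive. C8 is expected over C6 because para attack gives a cross-conjugated dienone in which both ring alkenes bear an oxygen donor (O7 and O1), in line with the para-selective Elbs reaction, whereas attack at C6 gives a less stabilised linearly conjugated dienone. O–C over C–C bond formation is favoured by sterics: C8 lies between two oxygenated carbons, so attack by C6'', C8'' or C3''' of 7 would build a tri- or tetra-ortho-substituted biaryl, while the phenol oxygen is unhindered. The excess of 7 and the slow addition of oxidant at low temperature are meant to hold back self-coupling of 9 and further oxidation of 12.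

Step 8
Reactants: 12 7-(benzyloxy)-8-{4-[5,7-bis(benzyloxy)-4-oxo-4H-chromen-2-yl]phenoxy}-5-hydroxy-2-(4-methoxyphenyl)-4H-chromen-4-one
Product: 13 5,7-dihydroxy-8-[4-(5,7-dihydroxy-4-oxo-4H-chromen-2-yl)phenoxy]-2-(4-methoxyphenyl)-4H-chromen-4-one
Conditions: H2 (1 atm), 10% Pd/C, THF/MeOH, rt
Reagents that add atoms: none
Why: Catalytic hydrogenolysis of the three benzylic C–O bonds; the aryl methyl ether and the diaryl ether are inert, and the aryl-conjugated C2=C3 bonds of the pyranones are reduced much more slowly, so the reaction should be stopped once hydrogen uptake for three benzyl groups is complete.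

## Compound list

1 | 2,4,6-trihydroxyacetophenone | CC(=O)c1c(O)cc(O)cc1O | starting material
2 | 1-[2,4-bis(benzyloxy)-6-hydroxyphenyl]ethan-1-one | CC(=O)c1c(O)cc(OCc2ccccc2)cc1OCc1ccccc1 | intermediate
3 | 4-hydroxybenzaldehyde | O=Cc1ccc(O)cc1 | starting material
4 | 4-(methoxymethoxy)benzaldehyde | COCOc1ccc(C=O)cc1 | intermediate
5 | (E)-1-[2,4-bis(benzyloxy)-6-hydroxyphenyl]-3-[4-(methoxymethoxy)phenyl]prop-2-en-1-one | COCOc1ccc(/C=C/C(=O)c2c(O)cc(OCc3ccccc3)cc2OCc2ccccc2)cc1 | intermediate
6 | 5,7-bis(benzyloxy)-2-[4-(methoxymethoxy)phenyl]-4H-chromen-4-one | COCOc1ccc(-c2cc(=O)c3c(OCc4ccccc4)cc(OCc4ccccc4)cc3o2)cc1 | intermediate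
7 | 5,7-bis(benzyloxy)-2-(4-hydroxyphenyl)-4H-chromen-4-one (5,7-di-O-benzylapigenin) | O=c1cc(-c2ccc(O)cc2)oc2cc(OCc3ccccc3)cc(OCc3ccccc3)c12 | intermediate
8 | acacetin, 5,7-dihydroxy-2-(4-methoxyphenyl)-4H-chromen-4-one | COc1ccc(-c2cc(=O)c3c(O)cc(O)cc3o2)cc1 | starting material
9 | 7-(benzyloxy)-5-hydroxy-2-(4-methoxyphenyl)-4H-chromen-4-one (7-O-benzylacacetin) | COc1ccc(-c2cc(=O)c3c(O)cc(OCc4ccccc4)cc3o2)cc1 | intermediate
10 | acetoxy{[7-(benzyloxy)-2-(4-methoxyphenyl)-4-oxo-4H-chromen-5-yl]oxy}(phenyl)iodine, the 5-O-bound trivalent iodine species formed in the flask | COc1ccc(-c2cc(=O)c3c(OI(OC(C)=O)c4ccccc4)cc(OCc4ccccc4)cc3o2)cc1 | intermediate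
11 | 8-{4-[5,7-bis(benzyloxy)-4-oxo-4H-chromen-2-yl]phenoxy}-7-(benzyloxy)-2-(4-methoxyphenyl)-8H-chromene-4,5-dione, racemic at C8, formed in the flask | COc1ccc(cc1)C2=CC(=O)C3=C(O2)C(Oc4ccc(cc4)-c5cc(=O)c6c(OCc7ccccc7)cc(OCc7ccccc7)cc6o5)C(OCc8ccccc8)=CC3=O | intermediate
12 | 7-(benzyloxy)-8-{4-[5,7-bis(benzyloxy)-4-oxo-4H-chromen-2-yl]phenoxy}-5-hydroxy-2-(4-methoxyphenyl)-4H-chromen-4-one | COc1ccc(-c2cc(=O)c3c(O)cc(OCc4ccccc4)c(Oc4ccc(-c5cc(=O)c6c(OCc7ccccc7)cc(OCc7ccccc7)cc6o5)cc4)c3o2)cc1 | intermediate
13 | 5,7-dihydroxy-8-[4-(5,7-dihydroxy-4-oxo-4H-chromen-2-yl)phenoxy]-2-(4-methoxyphenyl)-4H-chromen-4-one | COc1ccc(-c2cc(=O)c3c(O)cc(O)c(Oc4ccc(-c5cc(=O)c6c(O)cc(O)cc6o5)cc4)c3o2)cc1 | target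

## Step count and least certain steps

Total: 8 steps. Longest linear sequence: 6 steps (1, 3, 4, 5, 7, 8, from compound 1). Steps 2 and 6 are single-step side branches.

**Step 7 (key step).** Several processes can divert it:
- further oxidation of the newly formed ring, which as a para-oxygenated phenol is easier to oxidise than 9, leading to ketal or quinone formation at C8 and loss of the aryloxy group if water is present;
- carbon–carbon bond formation through C6''/C8'' of ring D or C3''' of ring F, which a fluoroalcohol medium tends to favour;
- attack at C6;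
- iodination of a ring A carbon by the oxidant in place of ligand exchange at the chelated oxygen;
- self-coupling of 9.

Slow addition, the excess of 7, exclusion of water and a reductive work-up that could return a doubly oxidised C8 ketal to 12 are the means within the step.

The fallback uses known chemistry, sets out from 9 and returns at 12. Elbs persulfate oxidation of 9 (K2S2O8, aq. KOH, pyridine, rt) should give potassium 7-(benzyloxy)-5-hydroxy-2-(4-methoxyphenyl)-4-oxo-4H-chromen-8-yl sulfate F1. Acid hydrolysis (aq. HCl, Na2SO3, 80 °C) would free 7-(benzyloxy)-5,8-dihydroxy-2-(4-methoxyphenyl)-4H-chromen-4-one F2. Nucleophilic aromatic substitution of 4-fluorobenzaldehyde by the non-chelated 8-hydroxyl (K2CO3, DMF, 90 °C, under argon) would give 4-{[7-(benzyloxy)-5-hydroxy-2-(4-methoxyphenyl)-4-oxo-4H-chromen-8-yl]oxy}benzaldehyde F3. Claisen–Schmidt condensation of F3 with 2 (KOH, EtOH/THF, rt) would give (E)-7-(benzyloxy)-8-(4-{3-[2,4-bis(benzyloxy)-6-hydroxyphenyl]-3-oxoprop-1-en-1-yl}phenoxy)-5-hydroxy-2-(4-methoxyphenyl)-4H-chromen-4-one F4. Iodine-catalysed cyclisation in DMSO at 120 °C would close ring E to 12.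

**Step 4.** The hydrogen iodide formed at 120 °C may cause acid-promoted loss of the 5''-benzyl ether (peri to the carbonyl) or of the methoxymethyl group, and ring D may be iodinated. Early loss of the methoxymethyl group alone would be harmless, since step 5 removes it anyway. The fallback sets out from 5 and returns at 6: base-mediated oxa-Michael ring closure (NaOAc, EtOH, reflux) to racemic 5,7-bis(benzyloxy)-2-[4-(methoxymethoxy)phenyl]chroman-4-one F5, then dehydrogenation with DDQ in refluxing dioxane.

**Step 8.** Partial saturation of the C2=C3 bonds, or incomplete cleavage because partly debenzylated material precipitates, may occur. The fallback goes from 12 directly to 13 by Lewis-acid dealkylation (BCl3, pentamethylbenzene as cation scavenger, CH2Cl2, −78 °C), which leaves the aryl methyl ether intact at this temperature. No new compound arises on this path (entry F0).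

**Step 1.** Statistical over- and under-alkylation and C-benzylation of the phloroglucinol ring may lower the return of 2. The fallback sets out from 1 and returns at 2: exhaustive benzylation (BnBr, 3.5 equiv, K2CO3, DMF, 80 °C) to 1-[2,4,6-tris(benzyloxy)phenyl]ethan-1-one F6, then chelation-controlled removal of one benzyl group ortho to the carbonyl with MgBr2·OEt2 in toluene/Et2O at 80 °C.

## Further compounds

F1 | step 7 | potassium 7-(benzyloxy)-5-hydroxy-2-(4-methoxyphenyl)-4-oxo-4H-chromen-8-yl sulfate | COc1ccc(-c2cc(=O)c3c(O)cc(OCc4ccccc4)c(OS(=O)(=O)[O-])c3o2)cc1.[K+]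
F2 | step 7 | 7-(benzyloxy)-5,8-dihydroxy-2-(4-methoxyphenyl)-4H-chromen-4-one | COc1ccc(-c2cc(=O)c3c(O)cc(OCc4ccccc4)c(O)c3o2)cc1
F3 | step 7 | 4-{[7-(benzyloxy)-5-hydroxy-2-(4-methoxyphenyl)-4-oxo-4H-chromen-8-yl]oxy}benzaldehyde | COc1ccc(-c2cc(=O)c3c(O)cc(OCc4ccccc4)c(Oc4ccc(C=O)cc4)c3o2)cc1
F4 | step 7 | (E)-7-(benzyloxy)-8-(4-{3-[2,4-bis(benzyloxy)-6-hydroxyphenyl]-3-oxoprop-1-en-1-yl}phenoxy)-5-hydroxy-2-(4-methoxyphenyl)-4H-chromen-4-one | COc1ccc(-c2cc(=O)c3c(O)cc(OCc4ccccc4)c(Oc4ccc(/C=C/C(=O)c5c(O)cc(OCc6ccccc6)cc5OCc5ccccc5)cc4)c3o2)cc1
F5 | step 4 | 5,7-bis(benzyloxy)-2-[4-(methoxymethoxy)phenyl]chroman-4-one (racemic) | COCOc1ccc(C2CC(=O)c3c(OCc4ccccc4)cc(OCc4ccccc4)cc3O2)cc1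
F0 | step 8 | none | none
F6 | step 1 | 1-[2,4,6-tris(benzyloxy)phenyl]ethan-1-one | CC(=O)c1c(OCc2ccccc2)cc(OCc2ccccc2)cc1OCc1ccccc1
A1 | alternative 1 | 8-(4-bromophenoxy)-5,7-dihydroxy-2-(4-methoxyphenyl)-4H-chromen-4-one | COc1ccc(-c2cc(=O)c3c(O)cc(O)c(Oc4ccc(Br)cc4)c3o2)cc1
A2 | alternative 1 | methyl 4-(4-bromophenoxy)-4-[6-(4-methoxyphenyl)-4-oxo-4H-pyran-2-yl]-3-oxobutanoate (racemic) | COC(=O)CC(=O)C(Oc1ccc(Br)cc1)c1cc(=O)cc(-c2ccc(OC)cc2)o1
A3 | alternative 2 | methyl 4-[2,4-bis(benzyloxy)-6-(methoxymethoxy)phenoxy]benzoate | COC(=O)c1ccc(Oc2c(OCOC)cc(OCc3ccccc3)cc2OCc2ccccc2)cc1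
A4 | alternative 2 | 1,5-bis(benzyloxy)-2-(ethynyloxy)-3-(methoxymethoxy)benzene | C#COc1c(OCOC)cc(OCc2ccccc2)cc1OCc1ccccc1
A5 | alternative 2 | methyl coumalate (methyl 2-oxo-2H-pyran-5-carboxylate) | COC(=O)c1ccc(=O)oc1
A6 | alternative 3 | 5,7-bis(benzyloxy)-8-[4-(5,7-dihydroxy-4-oxo-4H-chromen-2-yl)phenoxy]-2-(4-methoxyphenyl)-4H-chromen-4-one | COc1ccc(-c2cc(=O)c3c(OCc4ccccc4)cc(OCc4ccccc4)c(Oc4ccc(-c5cc(=O)c6c(O)cc(O)cc6o5)cc4)c3o2)cc1
A7 | alternative 3 | 5,7-bis(benzyloxy)-8-[4-(5-bromo-4-oxo-4H-pyran-2-yl)phenoxy]-2-(4-methoxyphenyl)-4H-chromen-4-one | COc1ccc(-c2cc(=O)c3c(OCc4ccccc4)cc(OCc4ccccc4)c(Oc4ccc(-c5cc(=O)c(Br)co5)cc4)c3o2)cc1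
A8 | alternative 3 | 1-methoxy-1,3-bis(trimethylsilyloxy)buta-1,3-diene (geometry at C1=C2 not defined) | C=C(O[Si](C)(C)C)C=C(OC)O[Si](C)(C)C
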